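**Assumptions (chemistry).** The target is treated as the open γ-hydroxy ketone as drawn; reversible closure to its five-membered hemiketal is taken not to change the outcome. Imide 1 (either enantiomer of this Evans imide) is taken as purchasable. Ring atoms are numbered as in cyclohex-2-en-1-one: C1 = ring C=O, C2=C3, C4 = C(OH)CH3, C5 = CH, C6 = C(CH3)2.

## Retrosynthetic overview

1. Target 22 ⇐ oxidation of the two secondary carbinols of triol 21 ⇐ Nozaki–Hiyama–Kishi union of lactol 14 (side-chain C=O carbon at the aldehyde level) with Z-vinyl iodide 19 (from but-2-yn-1-ol).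
2. Lactol 14 ⇐ enone lactone 13 ⇐ keto lactone 12: a temporary cis-fused γ-lactone (ring B: O on C4, CH2 on C5) fixes the cis C4–OH / C5–CH2 relation; it is closed onto exo-methylene ketone 11 (⇐ dione 10) and opened again in the coupling.
3. Dione 10 ⇐ aldehyde 6 + acrylonitrile 7: one photocatalytic operation makes C3–C4 (acyl radical addition) and C1–C6 (tertiary radical onto the nitrile carbon), a 3 + 3 construction of the carbocycle (ring A).
4. Enabling feature: in 6 the formyl C–H (future C4) and the tertiary isopropyl C–H (future C6) flank the stereogenic carbon C5. Both are hydridic C–H bonds that one hydrogen-atom-transfer photocatalyst can open in turn; acrylonitrile offers an acceptor carbon (C3) and, two atoms on, a nitrile carbon (C1) that ends as the ring ketone.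
5. Ring order: carbocycle A first (step 4), then the temporary lactone B (step 6, cleaved in steps 8 and 11); C5 comes from an Evans alkylation (step 1).

Key step: step 4

## Route

Step 1
Reactants: 1 (4R)-4-benzyl-3-(3-methylbutanoyl)-1,3-oxazolidin-2-one; 2 tert-butyl bromoacetate
Product: 4 tert-butyl (3R)-3-{[(4R)-4-benzyl-2-oxo-1,3-oxazolidin-3-yl]carbonyl}-4-methylpentanoate, via sodium enolate 3 (not isolated)
Conditions: NaN(SiMe3)2, THF, −78 °C; then 2, −78 to −20 °C
Reagents that add atoms: none
Why: Evans asymmetric alkylation, in which the chelated Z-enolate is alkylated on the face away from the benzyl group and so sets the future C5 as R.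

Step 2
Reactants: 4 tert-butyl (3R)-3-{[(4R)-4-benzyl-2-oxo-1,3-oxazolidin-3-yl]carbonyl}-4-methylpentanoate
Product: 5 tert-butyl (3R)-3-(hydroxymethyl)-4-methylpentanoate
Conditions: LiBH4, MeOH (1 equiv), Et2O, 0 °C
Reagents that add atoms: none
Why: Reductive removal of the oxazolidinone auxiliary (hydride reduction of the activated imide carbonyl) should leave the hindered tert-butyl ester and the stereocentre untouched.

Step 3
Reactants: 5 tert-butyl (3R)-3-(hydroxymethyl)-4-methylpentanoate
Product: 6 tert-butyl (3R)-3-formyl-4-methylpentanoate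
Conditions: Dess–Martin periodinane, NaHCO3, CH2Cl2, 0 °C; used crude
Reagents that add atoms: none
Why: Dess–Martin oxidation under buffered, non-basic conditions should give the α-branched aldehyde without epimerization.

Step 4
Reactants: 6 tert-butyl (3R)-3-formyl-4-methylpentanoate; 7 acrylonitrile
Product: 10 tert-butyl [(1R)-2,2-dimethyl-3,6-dioxocyclohexyl]acetate, via keto nitrile 8 (not isolated), via cyclic ketimine 9 (not isolated)
Conditions: (n-Bu4N)4W10O32 (4 mol%), 7 (1.05 equiv), MeCN, 390 nm LEDs, N2, 10–20 °C, irradiation continued after 7 is consumed; then 1 M aq HCl, THF, rt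
Reagents that add atoms: water, O
Why: Proposed new method: photoexcited decatungstate abstracts the formyl hydrogen of 6, the acyl radical adds to the CH2 terminus of acrylonitrile (C3–C4 bond) and back hydrogen transfer gives 8, after which the same catalyst abstracts the tertiary isopropyl C–H and the tertiary radical adds to the nitrile carbon (C1–C6 bond) to an iminyl radical that is reduced to ketimine 9 and hydrolysed to the dione. The closest known reaction types are the decatungstate-photocatalysed hydroacylation of electron-poor alkenes with aldehydes, the decatungstate alkylation of isobutyl ketones at the β-methine position and the cyclization of tertiary radicals (from metal hydride hydrogen atom transfer) onto nitriles to cyclic ketones; joining them in one cascade is the new element. The carbocycle is closed in the 6-exo-dig mode onto the C≡N bond. No stereocentre is formed, and C5 keeps its configuration because it is never a radical centre and the medium is neutral. The step needs site selectivity (formyl C–H before any C(sp3)–H, then the methine rather than the polarity-deactivated C–H bonds next to C=O, C≡N and CO2tBu) and needs the tertiary radical to find no free acrylonitrile, which the one-equivalent charge of 7 and the much faster first stage should provide; hydrogen abstraction at other sites is reversible and unproductive because only the C6 radical has an intramolecular acceptor within reach.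

Step 5
Reactants: 10 tert-butyl [(1R)-2,2-dimethyl-3,6-dioxocyclohexyl]acetate
Product: 11 tert-butyl [(1S)-2,2-dimethyl-6-methylidene-3-oxocyclohexyl]acetate
Conditions: Zn, CH2Br2, TiCl4, THF/CH2Cl2, 0 °C to rt
Reagents that add atoms: dibromomethane, BrCBr
Why: Takai–Lombardo methylenation is non-basic (no epimerization at C5) and should select the ketone next to the CH carbon over the one next to the quaternary carbon; the descriptor changes only because the priorities change.

Step 6
Reactants: 11 tert-butyl [(1S)-2,2-dimethyl-6-methylidene-3-oxocyclohexyl]acetate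
Product: 12 (3aR,7aS)-4,4,7a-trimethylhexahydro-1-benzofuran-2,5-dione
Conditions: Co(salen) (5 mol%), N-fluoro-2,4,6-trimethylpyridinium tetrafluoroborate, (Me2SiH)2O, PhCF3, rt
Reagents that add atoms: none
Why: Cobalt hydride hydrogen-atom-transfer hydroacyloxylation (Markovnikov, radical-polar crossover) puts H on the methylene carbon (which becomes the C4 methyl group), and the ester carbonyl oxygen on the C5 arm captures C4 with loss of isobutene; the three-atom tether allows only the cis-fused γ-lactone, which sets C4 relative to C5.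

Step 7
Reactants: 12 (3aR,7aS)-4,4,7a-trimethylhexahydro-1-benzofuran-2,5-dione
Product: 13 (3aR,7aS)-4,4,7a-trimethyl-3,3a,4,7a-tetrahydro-1-benzofuran-2,5-dione
Conditions: IBX, DMSO/PhF, 70 °C
Reagents that add atoms: none
Why: IBX dehydrogenation of a ketone to its enone can only give the C2=C3 double bond because the other α-carbon (C6) is quaternary.

Step 8
Reactants: 13 (3aR,7aS)-4,4,7a-trimethyl-3,3a,4,7a-tetrahydro-1-benzofuran-2,5-dione
Product: 14 (3aR,7aS)-4,4,7a-trimethyl-2,3,3a,4,5,7a-hexahydro-1-benzofuran-2,5-diol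
Conditions: i-Bu2AlH (2.3 equiv), CH2Cl2, −78 °C
Reagents that add atoms: none
Why: Diisobutylaluminium hydride reduction should give 1,2-reduction of the enone and half-reduction of the γ-lactone to the lactol; both new carbinol centres are left as mixtures because both are oxidized in step 12.

Step 9
Reactants: 15 but-2-yn-1-ol
Product: 17 (2Z)-3-iodobut-2-en-1-ol, via cyclic vinylalanate 16 (not isolated)
Conditions: NaAlH2(OCH2CH2OMe)2, THF, 0 °C to rt; then I2, −78 °C
Reagents that add atoms: iodine, II
Why: Hydroxyl-directed trans-hydroalumination of the propargylic alcohol followed by iodinolysis with retention should give the Z-iodide (I cis to CH2OH), the geometry required for the Z-enone.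

Step 10
Reactants: 17 (2Z)-3-iodobut-2-en-1-ol; 18 decanoyl chloride
Product: 19 (2Z)-3-iodobut-2-en-1-yl decanoate
Conditions: Et3N, DMAP (cat.), CH2Cl2, 0 °C
Reagents that add atoms: none
Why: Acylation (nucleophilic acyl substitution) of the primary allylic alcohol installs the decanoate before the coupling.

Step 11
Reactants: 14 (3aR,7aS)-4,4,7a-trimethyl-2,3,3a,4,5,7a-hexahydro-1-benzofuran-2,5-diol; 19 (2Z)-3-iodobut-2-en-1-yl decanoate
Product: 21 (2Z)-5-[(1R,2S)-2,5-dihydroxy-2,6,6-trimethylcyclohex-3-en-1-yl]-4-hydroxy-3-methylpent-2-en-1-yl decanoate, via alkenylchromium dichloride 20 (not isolated)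
Conditions: CrCl2 (6 equiv), NiCl2 (2 mol%), DMSO, rt
Reagents that add atoms: none
Why: Nozaki–Hiyama–Kishi coupling, in which the alkenylchromium reagent (formed with retention of the Z geometry) adds to the hydroxy aldehyde tautomer of the lactol and tolerates the ester and free hydroxyl groups; the new carbinol centre is not controlled because it is oxidized next.

Step 12
Reactants: 21 (2Z)-5-[(1R,2S)-2,5-dihydroxy-2,6,6-trimethylcyclohex-3-en-1-yl]-4-hydroxy-3-methylpent-2-en-1-yl decanoate
Product: 22 (2Z)-5-[(1R,2S)-2-hydroxy-2,6,6-trimethyl-5-oxocyclohex-3-en-1-yl]-3-methyl-4-oxopent-2-en-1-yl decanoate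
Conditions: Dess–Martin periodinane (3 equiv), NaHCO3, CH2Cl2, 0 °C to rt
Reagents that add atoms: none
Why: Dess–Martin oxidation of both secondary allylic alcohols should give the ring enone and the side-chain Z-enone, while the tertiary alcohol cannot be oxidized.

## Compound list

1 | (4R)-4-benzyl-3-(3-methylbutanoyl)-1,3-oxazolidin-2-one | CC(C)CC(=O)N1[C@H](Cc2ccccc2)COC1=O | starting material
2 | tert-butyl bromoacetate | CC(C)(C)OC(=O)CBr | starting material
3 | sodium (Z)-enolate of imide 1 | CC(C)/C=C(\[O-])N1[C@H](Cc2ccccc2)COC1=O.[Na+] | intermediate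
4 | tert-butyl (3R)-3-{[(4R)-4-benzyl-2-oxo-1,3-oxazolidin-3-yl]carbonyl}-4-methylpentanoate | CC(C)[C@H](C(=O)N1[C@H](Cc2ccccc2)COC1=O)CC(=O)OC(C)(C)C | intermediate
5 | tert-butyl (3R)-3-(hydroxymethyl)-4-methylpentanoate | CC(C)[C@H](CO)CC(=O)OC(C)(C)C | intermediate
6 | tert-butyl (3R)-3-formyl-4-methylpentanoate | CC(C)[C@H](C=O)CC(=O)OC(C)(C)C | intermediate
7 | acrylonitrile | C=CC#N | starting material
8 | tert-butyl (3R)-6-cyano-4-oxo-3-(propan-2-yl)hexanoate | CC(C)[C@H](C(=O)CCC#N)CC(=O)OC(C)(C)C | intermediate
9 | tert-butyl [(1R)-3-imino-2,2-dimethyl-6-oxocyclohexyl]acetate | CC(C)(C)OC(=O)C[C@H]1C(=O)CCC(=N)C1(C)C | intermediate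
10 | tert-butyl [(1R)-2,2-dimethyl-3,6-dioxocyclohexyl]acetate | CC(C)(C)OC(=O)C[C@H]1C(=O)CCC(=O)C1(C)C | intermediate
11 | tert-butyl [(1S)-2,2-dimethyl-6-methylidene-3-oxocyclohexyl]acetate | CC(C)(C)OC(=O)C[C@H]1C(=C)CCC(=O)C1(C)C | intermediate
12 | (3aR,7aS)-4,4,7a-trimethylhexahydro-1-benzofuran-2,5-dione (cis-fused keto lactone) | O=C1C[C@@H]2C(C)(C)C(=O)CC[C@]2(C)O1 | intermediate
13 | (3aR,7aS)-4,4,7a-trimethyl-3,3a,4,7a-tetrahydro-1-benzofuran-2,5-dione | O=C1C[C@@H]2C(C)(C)C(=O)C=C[C@]2(C)O1 | intermediate
14 | (3aR,7aS)-4,4,7a-trimethyl-2,3,3a,4,5,7a-hexahydro-1-benzofuran-2,5-diol (epimers at C2 and C5) | OC1C[C@@H]2C(C)(C)C(O)C=C[C@]2(C)O1 | intermediate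
15 | but-2-yn-1-ol | CC#CCO | starting material
16 | sodium 2,2-bis(2-methoxyethoxy)-3-methyl-2,5-dihydro-1,2-oxaalumol-2-uide (cyclic vinylalanate) | CC1=CCO[Al-]1(OCCOC)OCCOC.[Na+] | intermediate
17 | (2Z)-3-iodobut-2-en-1-ol | C/C(I)=C/CO | intermediate
18 | decanoyl chloride | CCCCCCCCCC(=O)Cl | starting material
19 | (2Z)-3-iodobut-2-en-1-yl decanoate | CCCCCCCCCC(=O)OC/C=C(/C)I | intermediate
20 | [(2Z)-4-(decanoyloxy)but-2-en-2-yl]chromium dichloride | CCCCCCCCCC(=O)OC/C=C(/C)[Cr](Cl)Cl | intermediate
21 | (2Z)-5-[(1R,2S)-2,5-dihydroxy-2,6,6-trimethylcyclohex-3-en-1-yl]-4-hydroxy-3-methylpent-2-en-1-yl decanoate (epimers at chain C4 and ring C5) | CCCCCCCCCC(=O)OC/C=C(/C)C(O)C[C@@H]1C(C)(C)C(O)C=C[C@]1(C)O | intermediate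
22 | (2Z)-5-[(1R,2S)-2-hydroxy-2,6,6-trimethyl-5-oxocyclohex-3-en-1-yl]-3-methyl-4-oxopent-2-en-1-yl decanoate | CCCCCCCCCC(=O)OC/C=C(/C)C(=O)C[C@@H]1C(C)(C)C(=O)C=C[C@]1(C)O | target

## Step count and risks

Total step count: 12. Longest linear sequence: 10 (steps 1–8, 11, 12).

**Step 4 (proposed new method).** Back hydrogen transfer to the tertiary radical may outrun its slow closure onto the nitrile. The radical may also be intercepted by residual acrylonitrile, or migrate its β-acyl group, and the α-branched acyl radical may lose CO before it adds. The fallback uses known chemistry, makes the two bonds separately and uses an alkene as radical precursor; it sets out from bromide 2 and returns at dione 10. The imide (4R)-4-benzyl-3-(3-methylbut-3-enoyl)-1,3-oxazolidin-2-one F1 would be alkylated with 2 as in step 1 to tert-butyl (3R)-3-{[(4R)-4-benzyl-2-oxo-1,3-oxazolidin-3-yl]carbonyl}-4-methylpent-4-enoate F2. LiOH/H2O2 would give (2R)-2-(2-tert-butoxy-2-oxoethyl)-3-methylbut-3-enoic acid F3, and EtSH/DCC/DMAP would give tert-butyl (3R)-3-[(ethylsulfanyl)carbonyl]-4-methylpent-4-enoate F4. Fukuyama coupling with IZnCH2CH2CN (PdCl2(PPh3)2 cat.) would give tert-butyl (3R)-6-cyano-4-oxo-3-(prop-1-en-2-yl)hexanoate F5. Fe(acac)3/PhSiH3 in EtOH (hydrogen atom transfer to the isopropenyl group, 6-exo closure of the tertiary radical onto the nitrile), then aqueous acid, should give 10 through ketimine 9.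

**Step 5.** Methylenation may occur at the more hindered carbonyl or at both, or Lewis-acid enolization toward C5 may erode the configuration. The fallback makes the C–CH3 bond by carbonyl addition and the C–O bond by ionization; it sets out from dione 10 and returns at keto lactone 12, replacing steps 5 and 6. MeLi/CeCl3 at −78 °C would add to the less hindered ketone to give tert-butyl [(1R)-6-hydroxy-2,2,6-trimethyl-3-oxocyclohexyl]acetate F6 (either C4 epimer). CF3CO2H would then remove the tert-butyl group and ionize the tertiary alcohol, so that the carboxyl group closes the same cis-fused lactone from both epimers.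

**Step 11.** The lactol of a tertiary alcohol may open too little to the hydroxy aldehyde for the alkenylchromium reagent to capture it, or the decanoate may migrate to the neighbouring new alkoxide. The fallback replaces the chromium coupling by an organolithium addition with late acylation; it sets out from lactol 14 and iodo alcohol 17 and returns at triol ester 21. Alcohol 17 would be silylated (TBSCl, imidazole) to tert-butyl{[(2Z)-3-iodobut-2-en-1-yl]oxy}dimethylsilane F7. Exchange with t-BuLi at −78 °C would give the alkenyllithium, which would be added in excess to 14 to give the silyl ether triol F8. Bu4NF would give the tetraol F9, and acylation of its only primary hydroxyl group with decanoyl chloride 18 (2,4,6-trimethylpyridine, −78 °C) would give 21.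

Further compounds
F1 | step 4 | (4R)-4-benzyl-3-(3-methylbut-3-enoyl)-1,3-oxazolidin-2-one | CC(=C)CC(=O)N1[C@H](Cc2ccccc2)COC1=O
F2 | step 4 | tert-butyl (3R)-3-{[(4R)-4-benzyl-2-oxo-1,3-oxazolidin-3-yl]carbonyl}-4-methylpent-4-enoate | CC(=C)[C@H](C(=O)N1[C@H](Cc2ccccc2)COC1=O)CC(=O)OC(C)(C)C
F3 | step 4 | (2R)-2-(2-tert-butoxy-2-oxoethyl)-3-methylbut-3-enoic acid | CC(=C)[C@H](C(=O)O)CC(=O)OC(C)(C)C
F4 | step 4 | tert-butyl (3R)-3-[(ethylsulfanyl)carbonyl]-4-methylpent-4-enoate | CC(=C)[C@H](C(=O)SCC)CC(=O)OC(C)(C)C
F5 | step 4 | tert-butyl (3R)-6-cyano-4-oxo-3-(prop-1-en-2-yl)hexanoate | CC(=C)[C@H](C(=O)CCC#N)CC(=O)OC(C)(C)C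
F6 | step 5 | tert-butyl [(1R)-6-hydroxy-2,2,6-trimethyl-3-oxocyclohexyl]acetate | CC(C)(C)OC(=O)C[C@H]1C(C)(O)CCC(=O)C1(C)C
F7 | step 11 | tert-butyl{[(2Z)-3-iodobut-2-en-1-yl]oxy}dimethylsilane | C/C(I)=C/CO[Si](C)(C)C(C)(C)C
F8 | step 11 | (1S,6R)-6-[(3Z)-5-{[tert-butyl(dimethyl)silyl]oxy}-2-hydroxy-3-methylpent-3-en-1-yl]-1,5,5-trimethylcyclohex-2-ene-1,4-diol | CC(C)(C)[Si](C)(C)OC/C=C(/C)C(O)C[C@@H]1C(C)(C)C(O)C=C[C@]1(C)O
F9 | step 11 | (1S,6R)-6-[(3Z)-2,5-dihydroxy-3-methylpent-3-en-1-yl]-1,5,5-trimethylcyclohex-2-ene-1,4-diol | OC/C=C(/C)C(O)C[C@@H]1C(C)(C)C(O)C=C[C@]1(C)O
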